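Ring B (C5–C6–C7–C8–C9–C10) is opened across C5–C6 and C7–C8, which excises C6–C7 as a two-carbon ketene equivalent. Meldrum's acid plays that part: it condenses with the aldehyde carbon C5 of an open-chain, enantioenriched 2-aryl-2-methyl aldehyde (quaternary C10 and the propanoate arm already in place), and the carbonyl thereby held cis to C10 acylates C8. The step exploits that C5 is the beta carbon of the C7 ketone and that C8 lies para to the C12 oxygen of ring C. The product is a 1(4H)-naphthalenone; its C5 stereocentre is then set by catalyst-controlled conjugate addition of the isopropenyl group, and ring C is oxidised to the hydroxyquinone last.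

Key step: step 5

Remark: abietane locants are used (C10 quaternary carbon; C5 carries the isopropenyl group; C6 ring B methylene; C7 ring B ketone; C8 and C9 the ring-fusion carbons next to C7 and C10; C11 and C14 quinone carbonyls; C12 bears OH; C13 bears isopropyl; C1–C3 the propanoate arm); the target is (5S,10S) and 3-isopropylcatechol is taken as purchasable.

Step 1
Reactants: 1 3-(propan-2-yl)benzene-1,2-diol
Product: 2 2-(propan-2-yl)-6-(propan-2-yloxy)phenol
Conditions: 2-bromopropane (1.1 equiv), K2CO3, DMF, 50 °C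
Reagents that add atoms: 2-bromopropane, CC(C)Br
Why: Williamson etherification in which the hydroxyl remote from the ring isopropyl group (the future C11 oxygen) should react first for steric reasons, so that the two catechol oxygens become distinguishable.

Step 2
Reactants: 2 2-(propan-2-yl)-6-(propan-2-yloxy)phenol
Product: 3 2-methoxy-1-(propan-2-yl)-3-(propan-2-yloxy)benzene
Conditions: MeI, K2CO3, DMF, 50 °C
Reagents that add atoms: iodomethane, CI
Why: Williamson methylation of the remaining hindered phenol (the future C12 oxygen) with the small electrophile iodomethane.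

Step 3
Reactants: 3 2-methoxy-1-(propan-2-yl)-3-(propan-2-yloxy)benzene; 4 3-methylcyclopent-2-en-1-one
Product: 8 triethyl{[(3S)-3-[3-methoxy-4-(propan-2-yl)-2-(propan-2-yloxy)phenyl]-3-methylcyclopent-1-en-1-yl]oxy}silane, via aryllithium 5 (not isolated), via aryl(dimethyl)aluminium 6 (not isolated), via aluminium enolate 7 (not isolated)
Conditions: n-BuLi, TMEDA, Et2O, 0 °C to rt; Me2AlCl, −78 °C to rt; 4, Cu(OTf)2 (5 mol %), chiral sulfonate-bearing imidazolinium salt (N-heterocyclic carbene precursor, 5 mol %), THF, −30 °C; Et3SiOTf, −78 to 0 °C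
Reagents that add atoms: triethylsilyl trifluoromethanesulfonate, CC[Si](CC)(CC)OS(=O)(=O)C(F)(F)F
Why: Directed ortho-metalation takes place at the only ring position ortho to an ether oxygen (C9), and copper-catalysed asymmetric conjugate addition of the derived arylaluminium reagent to the beta-methyl enone sets the quaternary centre C10 under control of the chiral carbene ligand (antipode chosen for the S enolate), the aluminium enolate being silylated on oxygen so that the enol double bond lies regiospecifically on the C10 side.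

Step 4
Reactants: 8 triethyl{[(3S)-3-[3-methoxy-4-(propan-2-yl)-2-(propan-2-yloxy)phenyl]-3-methylcyclopent-1-en-1-yl]oxy}silane
Product: 11 methyl (4R)-4-[3-methoxy-4-(propan-2-yl)-2-(propan-2-yloxy)phenyl]-4-methyl-5-oxopentanoate, via silyl ester aldehyde 9 (not isolated), via aldehyde acid 10 (not isolated)
Conditions: O3, CH2Cl2, −78 °C (Sudan red end point); Me2S, −78 °C to rt; aqueous work-up; Me3SiCHN2, MeOH/toluene, 0 °C
Reagents that add atoms: ozone, [O-][O+]=O; (trimethylsilyl)diazomethane, C[Si](C)(C)C=[N+]=[N-]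
Why: Ozonolysis should cleave the electron-rich enol ether double bond far faster than the arene, turning the silyloxy carbon into the carboxyl carbon C3 and its partner into the aldehyde carbon C5, and the acid is then methylated by the diazo reagent without touching the non-enolisable aldehyde or C10.

Step 5
Reactants: 11 methyl (4R)-4-[3-methoxy-4-(propan-2-yl)-2-(propan-2-yloxy)phenyl]-4-methyl-5-oxopentanoate; 12 2,2-dimethyl-1,3-dioxane-4,6-dione (Meldrum's acid)
Product: 15 methyl (4S)-6-methoxy-4-(3-methoxy-3-oxopropyl)-4-methyl-1-oxo-7-(propan-2-yl)-5-(propan-2-yloxy)-1,4-dihydronaphthalene-2-carboxylate, via alkylidene Meldrum's acid 13 (not isolated), via enone acid 14 (not isolated)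
Conditions: 12 (1.2 equiv), pyrrolidinium acetate (10 mol %), 4 Å molecular sieves, MeCN, rt; then Sc(OTf)3 (15 mol %), 80 °C; solvent exchange; MeI, KHCO3, DMF, rt
Reagents that add atoms: iodomethane, CI
Why: Proposed new method: amine-salt-catalysed Knoevenagel condensation of 12 with the non-enolisable aldehyde gives alkylidene 13, and on heating with Sc(OTf)3 the Meldrum carbonyl that is necessarily cis to C10 is attacked by arene carbon C8, the tetrahedral intermediate collapsing with loss of acetone to the 2-carboxy-1(4H)-naphthalenone 14, which is methylated in the same flask. The closest known reaction types are the Knoevenagel/O-acylation route from salicylaldehydes and Meldrum's acid to coumarin-3-carboxylic acids and the Sc(OTf)3-catalysed intramolecular Friedel–Crafts acylation of arenes by 5-alkyl Meldrum's acids; here an arene carbon takes the place of the phenol oxygen. Ring B closes by 6-exo-trig attack of C8 on the acyl carbon C7. No stereocentre is created, and C10, which bears no hydrogen, cannot epimerise. The step needs regioselective acylation at C8 and chemoselectivity over the propanoate ester: the tether lets only C8 (para to the C12 methoxy group) reach C7 in a six-membered transition state, both Meldrum carbonyls are equivalent so alkene geometry is immaterial, and the methyl ester is far less electrophilic than the Lewis-acid-bound Meldrum carbonyl.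

Step 6
Reactants: 15 methyl (4S)-6-methoxy-4-(3-methoxy-3-oxopropyl)-4-methyl-1-oxo-7-(propan-2-yl)-5-(propan-2-yloxy)-1,4-dihydronaphthalene-2-carboxylate; 16 4,4,5,5-tetramethyl-2-(prop-1-en-2-yl)-1,3,2-dioxaborolane
Product: 18 methyl 3-[(1S,2S)-7-methoxy-1-methyl-4-oxo-6-(propan-2-yl)-2-(prop-1-en-2-yl)-8-(propan-2-yloxy)-1,2,3,4-tetrahydronaphthalen-1-yl]propanoate, via beta-keto ester 17 (not isolated)
Conditions: 16 (2.5 equiv), [Rh(cod)Cl]2 (2.5 mol %), (S)-BINAP (6 mol %), KOH (20 mol %), 1,4-dioxane/H2O 10:1, 60 °C; solvent exchange; LiCl, DMSO/H2O, 140 °C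
Reagents that add atoms: none
Why: Hayashi–Miyaura conjugate alkenylation in which the chiral rhodium–alkenyl complex should add to C5 of the doubly activated alkene on the face anti to the propanoate arm at C10 (ligand antipode chosen by the usual cyclic-enone model so that catalyst control and substrate bias coincide), which sets C5 as S, followed by Krapcho demethoxycarbonylation of the beta-keto ester that clears C6 while the isolated methyl ester survives.

Step 7
Reactants: 18 methyl 3-[(1S,2S)-7-methoxy-1-methyl-4-oxo-6-(propan-2-yl)-2-(prop-1-en-2-yl)-8-(propan-2-yloxy)-1,2,3,4-tetrahydronaphthalen-1-yl]propanoate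
Product: 19 methyl 3-[(1S,2S)-8-hydroxy-7-methoxy-1-methyl-4-oxo-6-(propan-2-yl)-2-(prop-1-en-2-yl)-1,2,3,4-tetrahydronaphthalen-1-yl]propanoate
Conditions: BCl3 (3 equiv), CH2Cl2, −78 to −20 °C; cold aqueous work-up
Reagents that add atoms: none
Why: Lewis-acid ether cleavage in which the secondary isopropyl aryl ether ionises far more readily than the methyl ether, so that only the C11 phenol should be released while the low temperature spares the isopropenyl group.

Step 8
Reactants: 19 methyl 3-[(1S,2S)-8-hydroxy-7-methoxy-1-methyl-4-oxo-6-(propan-2-yl)-2-(prop-1-en-2-yl)-1,2,3,4-tetrahydronaphthalen-1-yl]propanoate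
Product: 20 methyl 3-[(1S,2S)-7-methoxy-1-methyl-4,5,8-trioxo-6-(propan-2-yl)-2-(prop-1-en-2-yl)-1,2,3,4,5,8-hexahydronaphthalen-1-yl]propanoate
Conditions: (KSO3)2NO (Fremy's salt, 2.5 equiv), KH2PO4 buffer, acetone/H2O, rt
Reagents that add atoms: potassium nitrosodisulfonate, [K+].[K+].[O]N(S(=O)(=O)[O-])S(=O)(=O)[O-]
Why: Teuber oxidation in which the phenoxyl radical of the C11 phenol is trapped by a second nitroxyl radical at the free para position C14 and loss of imidodisulfonate gives the para-quinone with the C12 methoxy group intact.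

Step 9
Reactants: 20 methyl 3-[(1S,2S)-7-methoxy-1-methyl-4,5,8-trioxo-6-(propan-2-yl)-2-(prop-1-en-2-yl)-1,2,3,4,5,8-hexahydronaphthalen-1-yl]propanoate
Product: 21 methyl 3-[(1S,2S)-7-hydroxy-1-methyl-4,5,8-trioxo-6-(propan-2-yl)-2-(prop-1-en-2-yl)-1,2,3,4,5,8-hexahydronaphthalen-1-yl]propanoate
Conditions: NaOH (2 equiv), THF/H2O, 0 °C, short reaction time; dilute HCl
Reagents that add atoms: sodium hydroxide, [Na+].[OH-]
Why: Addition–elimination of hydroxide at C12 of the vinylogous methyl ester should be much faster than saponification of the aliphatic methyl ester, and the resulting vinylogous carboxylate resists further attack until it is protonated on work-up.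

Compound list
1 | 3-(propan-2-yl)benzene-1,2-diol (3-isopropylcatechol) | CC(C)c1cccc(O)c1O | starting material
2 | 2-(propan-2-yl)-6-(propan-2-yloxy)phenol | CC(C)c1cccc(OC(C)C)c1O | intermediate
3 | 2-methoxy-1-(propan-2-yl)-3-(propan-2-yloxy)benzene | CC(C)c1cccc(OC(C)C)c1OC | intermediate
4 | 3-methylcyclopent-2-en-1-one | CC1=CC(=O)CC1 | starting material
5 | [3-methoxy-4-(propan-2-yl)-2-(propan-2-yloxy)phenyl]lithium | [Li]c1ccc(C(C)C)c(OC)c1OC(C)C | intermediate
6 | [3-methoxy-4-(propan-2-yl)-2-(propan-2-yloxy)phenyl]dimethylaluminium | C[Al](C)c1ccc(C(C)C)c(OC)c1OC(C)C | intermediate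
7 | dimethylaluminium (3S)-3-[3-methoxy-4-(propan-2-yl)-2-(propan-2-yloxy)phenyl]-3-methylcyclopent-1-en-1-olate | CC(C)c1ccc([C@]2(C)C=C(O[Al](C)C)CC2)c(OC(C)C)c1OC | intermediate
8 | triethyl{[(3S)-3-[3-methoxy-4-(propan-2-yl)-2-(propan-2-yloxy)phenyl]-3-methylcyclopent-1-en-1-yl]oxy}silane | CC(C)c1ccc([C@]2(C)C=C(O[Si](CC)(CC)CC)CC2)c(OC(C)C)c1OC | intermediate
9 | triethylsilyl (4R)-4-[3-methoxy-4-(propan-2-yl)-2-(propan-2-yloxy)phenyl]-4-methyl-5-oxopentanoate | CC(C)c1ccc([C@@](C)(CCC(=O)O[Si](CC)(CC)CC)C=O)c(OC(C)C)c1OC | intermediate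
10 | (4R)-4-[3-methoxy-4-(propan-2-yl)-2-(propan-2-yloxy)phenyl]-4-methyl-5-oxopentanoic acid | CC(C)c1ccc([C@@](C)(CCC(=O)O)C=O)c(OC(C)C)c1OC | intermediate
11 | methyl (4R)-4-[3-methoxy-4-(propan-2-yl)-2-(propan-2-yloxy)phenyl]-4-methyl-5-oxopentanoate | CC(C)c1ccc([C@@](C)(CCC(=O)OC)C=O)c(OC(C)C)c1OC | intermediate
12 | 2,2-dimethyl-1,3-dioxane-4,6-dione (Meldrum's acid) | CC1(C)OC(=O)CC(=O)O1 | starting material
13 | methyl (4S)-5-(2,2-dimethyl-4,6-dioxo-1,3-dioxan-5-ylidene)-4-[3-methoxy-4-(propan-2-yl)-2-(propan-2-yloxy)phenyl]-4-methylpentanoate | CC(C)c1ccc([C@@](C)(CCC(=O)OC)C=C2C(=O)OC(C)(C)OC2=O)c(OC(C)C)c1OC | intermediate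
14 | (4S)-6-methoxy-4-(3-methoxy-3-oxopropyl)-4-methyl-1-oxo-7-(propan-2-yl)-5-(propan-2-yloxy)-1,4-dihydronaphthalene-2-carboxylic acid | CC(C)c1cc2C(=O)C(C(=O)O)=C[C@](C)(CCC(=O)OC)c2c(OC(C)C)c1OC | intermediate
15 | methyl (4S)-6-methoxy-4-(3-methoxy-3-oxopropyl)-4-methyl-1-oxo-7-(propan-2-yl)-5-(propan-2-yloxy)-1,4-dihydronaphthalene-2-carboxylate | CC(C)c1cc2C(=O)C(C(=O)OC)=C[C@](C)(CCC(=O)OC)c2c(OC(C)C)c1OC | intermediate
16 | 4,4,5,5-tetramethyl-2-(prop-1-en-2-yl)-1,3,2-dioxaborolane (isopropenylboronic acid pinacol ester) | C=C(C)B1OC(C)(C)C(C)(C)O1 | starting material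
17 | methyl (2RS,3S,4S)-6-methoxy-4-(3-methoxy-3-oxopropyl)-4-methyl-1-oxo-7-(propan-2-yl)-3-(prop-1-en-2-yl)-5-(propan-2-yloxy)-1,2,3,4-tetrahydronaphthalene-2-carboxylate | C=C(C)[C@@H]1C(C(=O)OC)C(=O)c2cc(C(C)C)c(OC)c(OC(C)C)c2[C@@]1(C)CCC(=O)OC | intermediate
18 | methyl 3-[(1S,2S)-7-methoxy-1-methyl-4-oxo-6-(propan-2-yl)-2-(prop-1-en-2-yl)-8-(propan-2-yloxy)-1,2,3,4-tetrahydronaphthalen-1-yl]propanoate | C=C(C)[C@@H]1CC(=O)c2cc(C(C)C)c(OC)c(OC(C)C)c2[C@@]1(C)CCC(=O)OC | intermediate
19 | methyl 3-[(1S,2S)-8-hydroxy-7-methoxy-1-methyl-4-oxo-6-(propan-2-yl)-2-(prop-1-en-2-yl)-1,2,3,4-tetrahydronaphthalen-1-yl]propanoate | C=C(C)[C@@H]1CC(=O)c2cc(C(C)C)c(OC)c(O)c2[C@@]1(C)CCC(=O)OC | intermediate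
20 | methyl 3-[(1S,2S)-7-methoxy-1-methyl-4,5,8-trioxo-6-(propan-2-yl)-2-(prop-1-en-2-yl)-1,2,3,4,5,8-hexahydronaphthalen-1-yl]propanoate | C=C(C)[C@@H]1CC(=O)C2=C(C(=O)C(OC)=C(C(C)C)C2=O)[C@@]1(C)CCC(=O)OC | intermediate
21 | methyl 3-[(1S,2S)-7-hydroxy-1-methyl-4,5,8-trioxo-6-(propan-2-yl)-2-(prop-1-en-2-yl)-1,2,3,4,5,8-hexahydronaphthalen-1-yl]propanoate | C=C(C)[C@@H]1CC(=O)C2=C(C(=O)C(O)=C(C(C)C)C2=O)[C@@]1(C)CCC(=O)OC | target

Total step count: 9. Longest linear sequence: 9 steps (1 to 21; 4, 12 and 16 enter as purchased reactants).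

Steps most likely to fail

First, step 5, which carries the proposed new method. The alkylidene may be diverted by conjugate addition of a second molecule of 12 or by thermal fragmentation before C-acylation takes place, or acylation may not proceed at the conjugated carbonyl. The fallback for step 5 uses known reactions and sets out from aldehyde 11. The Knoevenagel condensation with 12 is run alone (pyrrolidinium acetate, CH2Cl2, 4 Å molecular sieves) and alkylidene 13 is isolated. Rhodium-catalysed asymmetric conjugate addition of 16 ([Rh(cod)Cl]2, chiral diene or BINAP ligand of the antipode giving 5S, KOH, dioxane/H2O) then gives methyl (4S,5S)-5-(2,2-dimethyl-4,6-dioxo-1,3-dioxan-5-yl)-4-[3-methoxy-4-(propan-2-yl)-2-(propan-2-yloxy)phenyl]-4,6-dimethylhept-6-enoate F1. Sc(OTf)3 (10 mol %) in MeNO2 at 100 °C effects the intramolecular Friedel–Crafts acylation of this enolisable Meldrum's acid. The resulting (2RS,3S,4S)-6-methoxy-4-(3-methoxy-3-oxopropyl)-4-methyl-1-oxo-7-(propan-2-yl)-3-(prop-1-en-2-yl)-5-(propan-2-yloxy)-1,2,3,4-tetrahydronaphthalene-2-carboxylic acid F2 loses carbon dioxide in the flask, and the route is rejoined at tetralone 18.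

Second, step 6. Carbometalation of the hindered, trisubstituted acceptor next to the quaternary centre may be slow, so that protodeboronation of 16 wins, or facial selectivity may be eroded. The fallback for step 6 sets out from 15: the isopropenyl group is delivered by the stoichiometric cuprate prepared from isopropenylmagnesium bromide and CuBr·SMe2 (THF, −78 °C), which relies on substrate control alone (attack anti to the propanoate arm on the nearly flat ring). Protonation gives beta-keto ester 17, the C5 epimers are separated if necessary, and Krapcho demethoxycarbonylation under the conditions of the main route returns to 18.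

Third, step 3. Poor conversion or enantioselectivity may result because the ortho-alkoxy arylaluminium reagent is hindered, and premature protonation of the enolate would lose the regiochemical information. The fallback for step 3 sets out from 3: aryllithium 5 is added to 3-ethoxycyclopent-2-en-1-one to give 3-ethoxy-1-[3-methoxy-4-(propan-2-yl)-2-(propan-2-yloxy)phenyl]cyclopent-2-en-1-ol F3. On acidic work-up this undergoes Stork–Danheiser transposition to 3-[3-methoxy-4-(propan-2-yl)-2-(propan-2-yloxy)phenyl]cyclopent-2-en-1-one F4. Copper-catalysed asymmetric conjugate addition of Me3Al (Cu(O2CC4H3S), the thiophene-2-carboxylate of monovalent copper, with a chiral phosphoramidite ligand, Et2O, −30 °C) then introduces the methyl group instead of the aryl group. This gives the same aluminium enolate 7, which is silylated with Et3SiOTf to rejoin the route at 8.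

Further compounds
F1 | step 5 | methyl (4S,5S)-5-(2,2-dimethyl-4,6-dioxo-1,3-dioxan-5-yl)-4-[3-methoxy-4-(propan-2-yl)-2-(propan-2-yloxy)phenyl]-4,6-dimethylhept-6-enoate | C=C(C)[C@H](C1C(=O)OC(C)(C)OC1=O)[C@](C)(CCC(=O)OC)c1ccc(C(C)C)c(OC)c1OC(C)C
F2 | step 5 | (2RS,3S,4S)-6-methoxy-4-(3-methoxy-3-oxopropyl)-4-methyl-1-oxo-7-(propan-2-yl)-3-(prop-1-en-2-yl)-5-(propan-2-yloxy)-1,2,3,4-tetrahydronaphthalene-2-carboxylic acid | C=C(C)[C@@H]1C(C(=O)O)C(=O)c2cc(C(C)C)c(OC)c(OC(C)C)c2[C@@]1(C)CCC(=O)OC
F0 | step 6 | none | none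
F3 | step 3 | 3-ethoxy-1-[3-methoxy-4-(propan-2-yl)-2-(propan-2-yloxy)phenyl]cyclopent-2-en-1-ol | CCOC1=CC(O)(c2ccc(C(C)C)c(OC)c2OC(C)C)CC1
F4 | step 3 | 3-[3-methoxy-4-(propan-2-yl)-2-(propan-2-yloxy)phenyl]cyclopent-2-en-1-one | O=C1C=C(c2ccc(C(C)C)c(OC)c2OC(C)C)CC1
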